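The trap in these flasks is one order drawn through whole curves: at 49 h the oak run holds 0.360 M of product and the alder run 0.210 M, so at one clock time the oak run holds more product, and a rate compared at that time is compared at two different amounts of product.

| flask | starting material | reagent | time |
|---|---|---|---|
| oak | 0.800 M | 0.960 M |  |
| elm | 0.320 M | 0.480 M |  |
| maple | 2.40 M | 0.960 M |  |
| alder | 0.800 M | 0.480 M |  |
| cedar | 2.40 M | 0.320 M | 49 h |

| run | time / h | [product] / M |
|---|---|---|
| oak run | 2.2 | 0.020 |
| oak run | 6.6 | 0.088 |
| oak run | 13 | 0.174 |
| oak run | 20 | 0.224 |
| oak run | 29 | 0.267 |
| oak run | 38 | 0.318 |
| oak run | 49 | 0.360 |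
| elm run | 2.2 | 0 |
| elm run | 6.6 | 0 |
| elm run | 13 | 0.026 |
| elm run | 20 | 0.042 |
| elm run | 29 | 0.063 |
| elm run | 38 | 0.075 |
| elm run | 49 | 0.072 |
| maple run | 2.2 | 0.157 |
| maple run | 6.6 | 0.643 |
| maple run | 13 | 0.798 |
| maple run | 20 | 0.863 |
| maple run | 29 | 0.913 |
| maple run | 38 | 0.944 |
| maple run | 49 | 0.944 |
| alder run | 2.2 | 0.005 |
| alder run | 6.6 | 0.028 |
| alder run | 13 | 0.062 |
| alder run | 20 | 0.087 |
| alder run | 29 | 0.128 |
| alder run | 38 | 0.150 |
| alder run | 49 | 0.210 |

(scatter of a reading: 0.01 M)

- reaction order in [reagent] at the outset, round the charge of the oak run, defined at two percent of the starting material turned into product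
- reaction order in [starting material] at the outset, round the charge of the oak run, defined at two percent of the starting material turned into product (one fixed amount of product, the same in the runs compared)
- product in the cedar run at 49 h, as a share of the starting material charged

- Overall: starting material + reagent -> product.
- Constant volume, constant temperature.
- "The second partner" is reagent.
- An order is taken over about fifteen percent of the charge, up and down.

I read the oak column against the alder column, each at its own time. Near the start, the oak run shows 0.020 M at 2.2 h and the alder run 0.028 M at 6.6 h. Their mean rates from zero divide to 0.467, which I carry as the same-product rate ratio ρ: the mean rate of one flask up to an amount of product over that of another flask up to about that amount. With the other charge equal, the order n is ln ρ over the ln of the charge ratio, so halving the reagent gives n = 1.10. This is a rough reading, since the scatter is half of the oak reading.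

Further down, the oak run's 0.174 M at 13 h and the alder run's 0.150 M at 38 h give ρ = 0.295, smaller than the early ratio, and n = 1.76. The orders asked belong to the early row, so I commit to the early value for reagent.

The maple run has no early row: its first reading is 0.157 M at 2.2 h. Against the oak run's 0.174 M it gives ρ = 5.33 and n = 1.52, a late value, so I put the early order in starting material lower, near 1.

The maple run reaches 0.944 M on 0.960 M of reagent, nearly all of it, so reagent is the limiting reagent there. The cedar charge allows 13.3%, and the share of reagent read in the maple run, applied to that ceiling, gives 13.1%. The cedar run holds a third of the maple run's reagent, so I take a little less.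

The forecast gives 1.6 (1.2 to 2.1) for reagent, above my 1.10, 1.4 (1 to 1.9) for starting material and 11% (9% to 12.7%) for the cedar run, on the ground that “Alder to oak (reagent doubled) gives a factor of about 3”.

The simulation gives 1.1 for reagent, 1.1 for starting material and 12.5% for the cedar run at 49 h, from this scheme:

    starting material ⇌ intermediate + by-product (0.2372 /h, 0.02596 /M/h)
    intermediate + reagent → product (0.02160 /M/h)
    starting material → decomposed substrate (0.09324 /h)
    starting material + reagent + product → 2 product (1.285 /M²/h)

At one amount of product, the alder run goes at 0.46 of the oak run's rate, beside my early ρ of 0.467, and the rule turns that ratio into n = 1.11. Against the oak run at that amount, the maple run has a rate ratio of 3.3 for a starting-material charge ratio of 3.00, and the same rule gives n = 1.08 in starting material.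

The runs were generated by integration for an exercise, noise included.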